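**Retrosynthetic overview** (ring atoms: O1, C2 stereocentre, C3 = CH2, C4 = C=O, C5 = CH, C6 = C–CH3)
- Target 10 ⇒ acyclic bromo enal 9. The only ring, the 2,3-dihydro-4H-pyran-4-one, is closed last at C3–C4 by a nickel/photoredox coupling of the formyl C–H with the primary C–Br.
- 9 ⇒ bromohydrin 7 + but-2-ynal 8: the O1–C6 enol-ether bond by oxa-Michael addition.
- 7 ⇒ epoxide 6 ⇒ bromide 2 + (R)-epichlorohydrin 3: the C2 stereocentre comes from the chiral pool, the (Z)-olefin chain from cis-11-eicosenol 1.
- Enabling feature: the vinylogous ester O1–C6(CH3)=C5–C4(=O) of the ring. In the open chain its C4 acyl radical is an O1-stabilised α-ketenyl radical, so the C5=C6 geometry can relax to the cis form that reaches C3; the same unit deactivates the C2–H toward hydrogen abstraction.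

Key step: step 5

Assumption: 1, 3 and 8 are bought; the enal from step 4 is taken to be mainly (E), which the route does not depend on.

**Step 1**
Reactants: 1 (Z)-icos-11-en-1-ol
Product: 2 (Z)-1-bromoicos-11-ene
Conditions: CBr4, PPh3, CH2Cl2, 0 °C to rt
Reagents that add atoms: carbon tetrabromide, BrC(Br)(Br)Br
Why: The Appel reaction should replace the primary hydroxyl by bromide through SN2 on the alkoxyphosphonium salt under neutral conditions that leave the (Z)-olefin untouched.

**Step 2**
Reactants: 2 (Z)-1-bromoicos-11-ene; 3 (R)-epichlorohydrin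
Product: 6 (R)-2-[(Z)-henicos-12-en-1-yl]oxirane, via icosenylmagnesium bromide 4 (not isolated), via chlorohydrin 5 (not isolated)
Conditions: Mg, THF, 40 °C; then 3, CuI (10 mol%), THF, −40 to 0 °C; then NaOH, MeOH/H2O, rt
Reagents that add atoms: none
Why: Copper-catalysed Grignard opening of the epoxide should occur by SN2 at the unsubstituted ring carbon of 3, leaving the chiral-pool stereocentre untouched, and hydroxide should then close the chlorohydrin alkoxide by intramolecular Williamson displacement to the (R)-epoxide.

**Step 3**
Reactants: 6 (R)-2-[(Z)-henicos-12-en-1-yl]oxirane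
Product: 7 (2R,14Z)-1-bromotricos-14-en-2-ol
Conditions: LiBr, AcOH, THF, rt
Reagents that add atoms: lithium bromide, [Li+].[Br-]
Why: Acid-assisted SN2 opening of the terminal epoxide by bromide should take place at the primary carbon, so the C–O stereocentre is retained.

**Step 4**
Reactants: 7 (2R,14Z)-1-bromotricos-14-en-2-ol; 8 but-2-ynal
Product: 9 (E)-3-{[(2R,14Z)-1-bromotricos-14-en-2-yl]oxy}but-2-enal
Conditions: DABCO (20 mol%), CH2Cl2, 0 °C to rt
Reagents that add atoms: none
Why: Amine-catalysed oxa-Michael (conjugate) addition of the secondary alcohol to the ynal should give the β-alkoxy enal, expected mainly as the (E) isomer, without touching the stereocentre.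

**Step 5**
Reactants: 9 (E)-3-{[(2R,14Z)-1-bromotricos-14-en-2-yl]oxy}but-2-enal
Product: 10 (R)-2-[(Z)-henicos-12-en-1-yl]-6-methyl-2,3-dihydro-4H-pyran-4-one
Conditions: [Ir(dF(CF3)ppy)2(dtbbpy)]PF6 (1 mol%), NiBr2(dme) (10 mol%), dtbbpy (10 mol%), quinuclidine (20 mol%), K2CO3 (1.5 equiv), 1,4-dioxane (5 mM), blue LEDs, rt
Reagents that add atoms: none
Why: Proposed new method: the light-excited iridium photocatalyst oxidises quinuclidine to its aminium radical, which abstracts the formyl hydrogen of 9 to give the acyl radical, while zerovalent nickel inserts into the primary C–Br bond; the tethered alkylnickel captures the acyl radical, the trivalent acyl(alkyl)nickel reductively eliminates the CH2–C(=O) bond, and the monovalent nickel is reduced back by the reduced photocatalyst while K2CO3 takes up HBr. The closest known reaction type is the intermolecular nickel/photoredox/hydrogen-atom-transfer coupling of aldehyde C–H bonds with alkyl bromides to ketones; new here are the intramolecular mode and the β-alkoxy enal as acyl donor. The only ring of the target is closed as a six-membered ring by C(sp3)–C(acyl) reductive elimination from a seven-membered nickelacycle. No new stereocentre arises, and the (R) centre stays as set by 3 because no bond to it is made or broken. The closure needs the ether oxygen and the acyl carbon cis on the enol-ether double bond, while 9 is mainly (E): the β-alkoxy acyl radical is in resonance with an α-ketenyl radical, O=C=CH–C•(CH3)–OR, stabilised by the ether oxygen, so rotation about the former double bond interconverts both geometries and only the cis form can reach nickel. Hydrogen abstraction should prefer the hydridic formyl C–H over the O–CH (deactivated by the vinylogous acyl group and the β-bromine) and the allylic CH2 groups, high dilution should suppress intermolecular ketone formation, and the isolated (Z)-olefin is not sensitised by the photocatalyst.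

**Compound list**
1 | (Z)-icos-11-en-1-ol | CCCCCCCC/C=C\CCCCCCCCCCO | starting material
2 | (Z)-1-bromoicos-11-ene | CCCCCCCC/C=C\CCCCCCCCCCBr | intermediate
3 | (R)-epichlorohydrin, (R)-2-(chloromethyl)oxirane | ClC[C@H]1CO1 | starting material
4 | (Z)-icos-11-en-1-ylmagnesium bromide | CCCCCCCC/C=C\CCCCCCCCCC[Mg]Br | intermediate
5 | (2R,14Z)-1-chlorotricos-14-en-2-ol (present as its magnesium alkoxide) | CCCCCCCC/C=C\CCCCCCCCCCC[C@@H](O)CCl | intermediate
6 | (R)-2-[(Z)-henicos-12-en-1-yl]oxirane | CCCCCCCC/C=C\CCCCCCCCCCC[C@@H]1CO1 | intermediate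
7 | (2R,14Z)-1-bromotricos-14-en-2-ol | CCCCCCCC/C=C\CCCCCCCCCCC[C@@H](O)CBr | intermediate
8 | but-2-ynal | CC#CC=O | starting material
9 | (E)-3-{[(2R,14Z)-1-bromotricos-14-en-2-yl]oxy}but-2-enal | CCCCCCCC/C=C\CCCCCCCCCCC[C@@H](O/C(C)=C/C=O)CBr | intermediate
10 | (R)-2-[(Z)-henicos-12-en-1-yl]-6-methyl-2,3-dihydro-4H-pyran-4-one | CCCCCCCC/C=C\CCCCCCCCCCC[C@@H]1CC(=O)C=C(C)O1 | target

Total step count: 5. Longest linear sequence: 5 steps.

**Steps most likely to fail**

Step 5 (Proposed new method). Ring closure may be outrun by several processes: slow relaxation of the (E) acyl radical to the cis form, loss of the alkoxy group by addition–elimination of quinuclidine at the enal β-carbon (the freed bromohydrin alkoxide would close to the epoxide), β-elimination at nickel, intermolecular coupling, or allylic hydrogen abstraction that scrambles the chain olefin. The fallback uses known chemistry and sets out from epoxide 6. Opening with LiC≡CH·H2NCH2CH2NH2 in DMSO should give (4R,16Z)-pentacos-16-en-1-yn-4-ol F1. 1,3-Dipolar cycloaddition of its terminal alkyne with acetonitrile oxide (acetaldoxime, NCS, then Et3N, CH2Cl2) should give (2R,14Z)-1-(3-methylisoxazol-5-yl)tricos-14-en-2-ol F2. Reductive N–O cleavage with Mo(CO)6 in MeCN/H2O at 80 °C should give the enaminone (2Z,6R,18Z)-2-amino-6-hydroxyheptacosa-2,18-dien-4-one F3. Aqueous HCl in THF should close it with loss of ammonia, and the fallback comes back to the route at target 10.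

Step 4. The amine may close the bromohydrin to the epoxide or be alkylated by the bromide faster than the hindered alcohol adds to the β-substituted ynal. The base-free fallback sets out from 7. Acetylation (Ac2O, pyridine) should give (2R,14Z)-1-bromotricos-14-en-2-yl acetate F4. Petasis methylenation (Cp2TiMe2, toluene, 65 °C) should give (2R,14Z)-1-bromo-2-(prop-1-en-2-yloxy)tricos-14-ene F5. Vilsmeier–Haack formylation of this enol ether (POCl3, DMF, CH2Cl2, 0 °C; then aqueous NaOAc) should give the β-alkoxy enal, coming back to the route at 9.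

Step 2. Competing attack of the organometallic at the chloromethyl carbon would lower regio- and enantiopurity, and Wurtz coupling may consume the bromide. The fallback sets out from 2. Alkylation of lithioacetonitrile (n-BuLi, MeCN, THF, −78 °C) should give (Z)-docos-13-enenitrile F6. Reduction with i-Bu2AlH and acidic work-up should give (Z)-docos-13-enal F7. Corey–Chaykovsky epoxidation (trimethylsulfonium iodide, KOt-Bu, DMSO) should give racemic 2-[(Z)-henicos-12-en-1-yl]oxirane F8. Hydrolytic kinetic resolution with (R,R)-(salen)Co(OAc) and 0.55 equiv H2O is expected to hydrolyse the (S)-epoxide faster and leave the (R)-epoxide, coming back to the route at 6.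

**Further compounds**
F1 | step 5 | (4R,16Z)-pentacos-16-en-1-yn-4-ol | CCCCCCCC/C=C\CCCCCCCCCCC[C@@H](O)CC#C
F2 | step 5 | (2R,14Z)-1-(3-methylisoxazol-5-yl)tricos-14-en-2-ol | CCCCCCCC/C=C\CCCCCCCCCCC[C@@H](O)Cc1cc(C)no1
F3 | step 5 | (2Z,6R,18Z)-2-amino-6-hydroxyheptacosa-2,18-dien-4-one | CCCCCCCC/C=C\CCCCCCCCCCC[C@@H](O)CC(=O)/C=C(/C)N
F4 | step 4 | (2R,14Z)-1-bromotricos-14-en-2-yl acetate | CCCCCCCC/C=C\CCCCCCCCCCC[C@@H](OC(C)=O)CBr
F5 | step 4 | (2R,14Z)-1-bromo-2-(prop-1-en-2-yloxy)tricos-14-ene | CCCCCCCC/C=C\CCCCCCCCCCC[C@@H](OC(C)=C)CBr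
F6 | step 2 | (Z)-docos-13-enenitrile | CCCCCCCC/C=C\CCCCCCCCCCCC#N
F7 | step 2 | (Z)-docos-13-enal | CCCCCCCC/C=C\CCCCCCCCCCCC=O
F8 | step 2 | racemic 2-[(Z)-henicos-12-en-1-yl]oxirane | CCCCCCCC/C=C\CCCCCCCCCCCC1CO1
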